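**Retrosynthetic overview**
1. Feature: the C5–C8 carbocycle, fused to the 4-pyranone at C4a/C8a, carries O5, O6 and O7 on one face and Cl8 on the other. C5 and C8 are the para carbons of a 5-hydroxychromone, so this ring is bought as a benzene ring and dearomatised, with C8 stored as a ketal carbon.
2. C8–Cl comes from SN2 inversion of an all-cis C8 mesylate. The mesylate comes from convex-face hydride reduction of the C8 ketone released from the ketal.
3. C6–O and C7–O come from OsO4·TMEDA dihydroxylation of C6=C7, steered by the free C5 hydroxyl of a 5-hydroxy-8,8-dimethoxy-5,8-dihydrochromone. C5 is the only centre set by a catalyst (CBS reduction of the quinone 8-monoketal).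
4. The quinone monoketal comes from PhI(OAc)2/MeOH oxidation of the 5-hydroxy-2-phenethylchromone, which is built by Claisen condensation and cyclodehydration from 2',6'-dihydroxyacetophenone and methyl dihydroisoferulate.
5. Ring order: both carbocycles are purchased as arenes, the pyranone is the only ring of the target that is closed (step 2), and the dioxolane of steps 7–12 is temporary.

Key step: step 6

Remark: chromone numbering (O1 to C8a) is kept for all bicyclic compounds, β is the face of O5, and R is the C2 side chain 2-[4-methoxy-3-(methoxymethoxy)phenyl]ethyl; the C5 carbinol of the dihydrochromone has the geometry of C5 in the target but the descriptor R, because sp2 C6 ranks below C4a there.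

**Step 1**
Reactants: 1 3-(3-hydroxy-4-methoxyphenyl)propanoic acid
Product: 2 methyl 3-(3-hydroxy-4-methoxyphenyl)propanoate
Conditions: MeOH, H2SO4 (cat.), reflux
Reagents that add atoms: methanol, CO
Why: Fischer esterification turns the acid into an acyl donor for the Claisen step, and the phenol and the aryl methyl ether are inert to methanolic acid.

**Step 2**
Reactants: 2 methyl 3-(3-hydroxy-4-methoxyphenyl)propanoate; 3 2',6'-dihydroxyacetophenone
Product: 5 5-hydroxy-2-[2-(3-hydroxy-4-methoxyphenyl)ethyl]chromone, via aryl 1,3-diketone 4 (not isolated)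
Conditions: 3, LiHMDS (5.5 equiv), THF, −78 → 0 °C; 2, 0 °C → rt; aq HCl; crude 4, AcOH, H2SO4 (cat.), 90 °C
Reagents that add atoms: none
Why: Crossed Claisen condensation of the lithium polyanion of 3 (two phenoxides plus the methyl ketone enolate) with ester 2, driven by diketonate formation, followed by acid cyclodehydration of the o-hydroxyaryl 1,3-diketone (the classical chromone synthesis), closes the pyranone, and only one chromone can result because the two phenolic hydroxyls of 4 are equivalent.

**Step 3**
Reactants: 5 5-hydroxy-2-[2-(3-hydroxy-4-methoxyphenyl)ethyl]chromone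
Product: 6 5-hydroxy-2-R-chromone
Conditions: MOMCl (1.1 equiv), i-Pr2NEt, CH2Cl2, 0 °C → rt
Reagents that add atoms: chloromethyl methyl ether, COCCl
Why: O-Alkylation with MOMCl should be selective for the side-chain phenol because the C5 hydroxyl is held in a resonance-assisted hydrogen bond to the C4 carbonyl (the selectivity used for 5-hydroxyflavones), and the acetal is installed only now so that it never meets the acid of step 2.

**Step 4**
Reactants: 6 5-hydroxy-2-R-chromone
Product: 8 8,8-dimethoxy-2-R-chromene-4,5(8H)-dione, via 5-hydroxy-8-methoxychromone 7 (not isolated)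
Conditions: PhI(OAc)2 (2.2 equiv), MeOH, 0 °C → rt; solid NaHCO3
Reagents that add atoms: methanol, CO
Why: In this hypervalent-iodine oxidative dearomatisation of a phenol in methanol, the first equivalent methoxylates the free para carbon C8 and the dienone tautomerises to hydroquinone monoether 7, the second equivalent converts 7 into the quinone dimethyl monoketal, and the side-chain ring has no free hydroxyl through which the iodane could engage it.

**Step 5**
Reactants: 8 8,8-dimethoxy-2-R-chromene-4,5(8H)-dione
Product: 9 (5R)-5-hydroxy-8,8-dimethoxy-2-R-5,8-dihydrochromen-4-one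
Conditions: (S)-Me-CBS (0.3 equiv), catecholborane (1.8 equiv), toluene–CH2Cl2, −78 °C; MeOH, then pH 10 carbonate buffer; Et3N-washed silica
Reagents that add atoms: none
Why: In this Corey–Bakshi–Shibata reduction the C5 ketone should bind the oxazaborolidine through the lone pair on the side of the unsubstituted C6–H flank, so the fully substituted C4a flank acts as the large group and the (S)-catalyst gives the (5R)-carbinol, while the vinylogous-ester C4 carbonyl is too electron-rich to be reduced and the acid-free work-up guards against loss of methanol with rearomatisation.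

**Step 6**
Reactants: 9 (5R)-5-hydroxy-8,8-dimethoxy-2-R-5,8-dihydrochromen-4-one
Product: 11 (5S,6S,7S)-5,6,7-trihydroxy-8,8-dimethoxy-2-R-5,6,7,8-tetrahydrochromen-4-one, via osmate(VI) ester TMEDA chelate 10 (not isolated)
Conditions: OsO4 (1.05 equiv), TMEDA (1.1 equiv), CH2Cl2, −78 °C; then sat. aq Na2SO3, THF, 65 °C
Reagents that add atoms: osmium tetroxide, O=[Os](=O)(=O)=O
Why: The preformed OsO4·TMEDA chelate adds to C6=C7 in a concerted suprafacial [3+2] cycloaddition, and the diamine makes the oxo ligands basic enough to accept a hydrogen bond from the C5 hydroxyl, which holds the reagent on the β face; the closest known reaction type is the hydrogen-bond-directed dihydroxylation of cyclic allylic alcohols with stoichiometric OsO4/TMEDA. No ring of the target is closed, since only the five-membered osmate ring of 10 forms in the cycloaddition and sulfite opens it again. C6 and C7 are set together, cis to each other by the suprafacial addition and cis to O5 by the hydrogen bond, so both derive from the single catalyst-set centre C5. The step needs contrasteric facial selectivity and site selectivity: the C8 ketal presents one methoxy group to each face and is therefore neutral, and C6=C7 is the only alkene outside the electron-poor pyranone and the arene. The open point is that the C5 hydroxyl also lies within reach of the strongly accepting C4 carbonyl oxygen, so CH2Cl2 at −78 °C without protic or donor cosolvent is chosen to favour binding to osmium. The cold, basic medium and the non-acidic osmate cleavage also keep 9 from losing methanol.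

**Step 7**
Reactants: 11 (5S,6S,7S)-5,6,7-trihydroxy-8,8-dimethoxy-2-R-5,6,7,8-tetrahydrochromen-4-one
Product: 12 (5S,6S,7S)-5-hydroxy-6,7-(isopropylidenedioxy)-8,8-dimethoxy-2-R-5,6,7,8-tetrahydrochromen-4-one
Conditions: Me2C(OMe)2 (5 equiv), PPTS (0.1 equiv), CH2Cl2, rt
Reagents that add atoms: 2,2-dimethoxypropane, COC(C)(C)OC
Why: In this acid-catalysed transketalisation under equilibrating conditions the 6,7-dioxolane should prevail over the 5,6-isomer because it leaves the C5 hydroxyl in its six-membered hydrogen bond to the C4 carbonyl, any 5,6-isomer can be resubmitted, and the excess reagent keeps the C8 ketal intact.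

**Step 8**
Reactants: 12 (5S,6S,7S)-5-hydroxy-6,7-(isopropylidenedioxy)-8,8-dimethoxy-2-R-5,6,7,8-tetrahydrochromen-4-one
Product: 13 (5S,6R,7S)-5-(tert-butyldimethylsilyloxy)-6,7-(isopropylidenedioxy)-8,8-dimethoxy-2-R-5,6,7,8-tetrahydrochromen-4-one
Conditions: TBSCl, imidazole, DMAP (cat.), DMF, rt → 40 °C
Reagents that add atoms: tert-butyldimethylsilyl chloride, CC(C)(C)[Si](C)(C)Cl
Why: Imidazole-promoted silylation caps the only free hydroxyl so that it cannot be sulfonylated in step 11, it locks the dioxolane at O6/O7, and its basic medium spares ketal, dioxolane and MOM ether (geometry unchanged; the C6 descriptor changes only because silicon raises the rank of C5).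

**Step 9**
Reactants: 13 (5S,6R,7S)-5-(tert-butyldimethylsilyloxy)-6,7-(isopropylidenedioxy)-8,8-dimethoxy-2-R-5,6,7,8-tetrahydrochromen-4-one
Product: 14 (5S,6R,7S)-5-(tert-butyldimethylsilyloxy)-6,7-(isopropylidenedioxy)-2-R-6,7-dihydro-5H-chromene-4,8-dione
Conditions: p-TsOH·H2O (0.1 equiv), acetone–H2O 20:1, rt
Reagents that add atoms: water, O
Why: In this acid-catalysed ketal hydrolysis in wet acetone the acyclic dimethyl ketal loses its methanol irreversibly to the dilute medium, whereas the dioxolane is held in place by the solvent acetone, and a hindered secondary TBS ether and an aryl MOM ether should tolerate catalytic sulfonic acid at room temperature.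

**Step 10**
Reactants: 14 (5S,6R,7S)-5-(tert-butyldimethylsilyloxy)-6,7-(isopropylidenedioxy)-2-R-6,7-dihydro-5H-chromene-4,8-dione
Product: 15 (5S,6R,7R,8S)-5-(tert-butyldimethylsilyloxy)-8-hydroxy-6,7-(isopropylidenedioxy)-2-R-5,6,7,8-tetrahydrochromen-4-one (O5 to O8 all β)
Conditions: NaBH4, CeCl3·7H2O, MeOH, −78 °C
Reagents that add atoms: none
Why: Luche reduction delivers hydride 1,2 to the very electrophilic C8 ketone from the convex α face, opposite the cis-fused dioxolane and the C5 silyloxy group, which places O8 cis to O7, and the cold, nearly neutral medium avoids β-elimination of O6 and leaves the pyranone untouched.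

**Step 11**
Reactants: 15 (5S,6R,7R,8S)-5-(tert-butyldimethylsilyloxy)-8-hydroxy-6,7-(isopropylidenedioxy)-2-R-5,6,7,8-tetrahydrochromen-4-one
Product: 16 (5S,6R,7S,8S)-8-mesylate of 15
Conditions: MsCl, Et3N, CH2Cl2, −10 °C
Reagents that add atoms: methanesulfonyl chloride, CS(=O)(=O)Cl
Why: Sulfonylation of the only free hydroxyl proceeds at oxygen and therefore with retention at C8, and a mesylate is preferred to a triflate because triflic anhydride would also attack the nucleophilic pyranone carbonyl.

**Step 12**
Reactants: 16 (5S,6R,7S,8S)-8-mesylate of 15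
Product: 17 (5S,6R,7S,8R)-5-(tert-butyldimethylsilyloxy)-8-chloro-6,7-(isopropylidenedioxy)-2-R-5,6,7,8-tetrahydrochromen-4-one (Cl α)
Conditions: LiCl (10 equiv), DMF, 50 °C
Reagents that add atoms: lithium chloride, [Li+].[Cl-]
Why: In this SN2 displacement with inversion, chloride enters from the open α face anti to the β mesylate at a carbon bound to C8a of the electron-poor pyranone, which speeds SN2 and disfavours ionisation, no β-oriented oxygen can participate from the rear, and an epimerising second chloride exchange would have to come from the shielded β face.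

**Step 13**
Reactants: 17 (5S,6R,7S,8R)-5-(tert-butyldimethylsilyloxy)-8-chloro-6,7-(isopropylidenedioxy)-2-R-5,6,7,8-tetrahydrochromen-4-one
Product: 18 (5S,6S,7S,8R)-8-chloro-5,6,7-trihydroxy-2-[2-(3-hydroxy-4-methoxyphenyl)ethyl]-5,6,7,8-tetrahydrochromen-4-one
Conditions: 2 M aq HCl–THF 1:1, rt → 40 °C
Reagents that add atoms: none
Why: Global acid hydrolysis removes dioxolane, silyl ether and MOM acetal in one operation, the trans chlorohydrin never meets base so epoxide closure is excluded, and the C8–Cl bond should resist solvolysis because a cation there would be conjugated with the enone.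

**Compound list**
1 | 3-(3-hydroxy-4-methoxyphenyl)propanoic acid | COc1ccc(CCC(=O)O)cc1O | starting material
2 | methyl 3-(3-hydroxy-4-methoxyphenyl)propanoate | COc1ccc(CCC(=O)OC)cc1O | intermediate
3 | 2',6'-dihydroxyacetophenone | CC(=O)c1c(O)cccc1O | starting material
4 | 1-(2,6-dihydroxyphenyl)-5-(3-hydroxy-4-methoxyphenyl)pentane-1,3-dione (not isolated) | COc1ccc(CCC(=O)CC(=O)c2c(O)cccc2O)cc1O | intermediate
5 | 5-hydroxy-2-[2-(3-hydroxy-4-methoxyphenyl)ethyl]chromone | COc1ccc(CCc2cc(=O)c3c(O)cccc3o2)cc1O | intermediate
6 | 5-hydroxy-2-{2-[4-methoxy-3-(methoxymethoxy)phenyl]ethyl}chromone | COc1ccc(CCc2cc(=O)c3c(O)cccc3o2)cc1OCOC | intermediate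
7 | 5-hydroxy-8-methoxy-2-R-chromone (not isolated) | COc1ccc(CCc2cc(=O)c3c(O)ccc(OC)c3o2)cc1OCOC | intermediate
8 | 8,8-dimethoxy-2-R-chromene-4,5(8H)-dione (quinone 8-monoketal) | COc1ccc(CCc2cc(=O)c3c(o2)C(OC)(OC)C=CC3=O)cc1OCOC | intermediate
9 | (5R)-5-hydroxy-8,8-dimethoxy-2-R-5,8-dihydrochromen-4-one | COc1ccc(CCc2cc(=O)c3c(o2)C(OC)(OC)C=C[C@H]3O)cc1OCOC | intermediate
10 | dioxoosmium(VI) 6,7-glycolate TMEDA chelate of 11 (not isolated) | COc1ccc(CCc2cc(=O)c3c(o2)C(OC)(OC)[C@H]4O[Os-2]5(=O)(=O)([N+](C)(C)CC[N+]5(C)C)O[C@H]4[C@H]3O)cc1OCOC | intermediate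
11 | (5S,6S,7S)-5,6,7-trihydroxy-8,8-dimethoxy-2-R-5,6,7,8-tetrahydrochromen-4-one | COc1ccc(CCc2cc(=O)c3c(o2)C(OC)(OC)[C@@H](O)[C@@H](O)[C@H]3O)cc1OCOC | intermediate
12 | (5S,6S,7S)-6,7-acetonide of 11 | COc1ccc(CCc2cc(=O)c3c(o2)C(OC)(OC)[C@H]4OC(C)(C)O[C@H]4[C@H]3O)cc1OCOC | intermediate
13 | (5S,6R,7S)-5-O-TBS ether of 12 | COc1ccc(CCc2cc(=O)c3c(o2)C(OC)(OC)[C@H]4OC(C)(C)O[C@H]4[C@H]3O[Si](C)(C)C(C)(C)C)cc1OCOC | intermediate
14 | (5S,6R,7S)-8-ketone | COc1ccc(CCc2cc(=O)c3c(o2)C(=O)[C@H]4OC(C)(C)O[C@H]4[C@H]3O[Si](C)(C)C(C)(C)C)cc1OCOC | intermediate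
15 | (5S,6R,7R,8S)-8-alcohol, all-cis | COc1ccc(CCc2cc(=O)c3c(o2)[C@@H](O)[C@H]4OC(C)(C)O[C@H]4[C@H]3O[Si](C)(C)C(C)(C)C)cc1OCOC | intermediate
16 | (5S,6R,7S,8S)-8-mesylate | COc1ccc(CCc2cc(=O)c3c(o2)[C@@H](OS(C)(=O)=O)[C@H]4OC(C)(C)O[C@H]4[C@H]3O[Si](C)(C)C(C)(C)C)cc1OCOC | intermediate
17 | (5S,6R,7S,8R)-8-chloride, Cl trans to O7 | COc1ccc(CCc2cc(=O)c3c(o2)[C@H](Cl)[C@H]4OC(C)(C)O[C@H]4[C@H]3O[Si](C)(C)C(C)(C)C)cc1OCOC | intermediate
18 | (5S,6S,7S,8R)-8-chloro-5,6,7-trihydroxy-2-[2-(3-hydroxy-4-methoxyphenyl)ethyl]-5,6,7,8-tetrahydrochromen-4-one | COc1ccc(CCc2cc(=O)c3c(o2)[C@H](Cl)[C@@H](O)[C@@H](O)[C@H]3O)cc1O | target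

**Step count**
Total step count: 13. Longest linear sequence: 13 steps (1 → 18); 3 enters at step 2.

**Steps most likely to fail**

Step 6. The C5 hydroxyl may stay hydrogen-bonded to the C4 carbonyl oxygen. The osmium complex would then not be anchored and would add anti to O5, so facial selectivity would be lost or reversed. The fallback replaces direction by steric control and corrects C5 afterwards.
- It sets out from 8, which is reduced with (R)-Me-CBS/catecholborane to the (5S)-dienol ketal F1.
- F1 is silylated (TBSCl, imidazole, DMF) to the 5-O-TBS dienol ketal F2.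
- Upjohn dihydroxylation (OsO4 cat., NMO, acetone–H2O) should then occur anti to the bulky silyloxy group and give the 5,6-trans-6,7-cis diol F3, which already has the correct C6 and C7.
- Acetonide formation (Me2C(OMe)2, PPTS) gives the 5-epi silyl acetonide F4, and TBAF gives the 5-epi alcohol F5.
- Dess–Martin oxidation gives the C5 ketone F6.
- Luche reduction of F6 from the convex α face should give the β carbinol, and the route is rejoined at 12.

Step 5. The two sp2 flanks of the C5 ketone may be poorly discriminated, or the catalyst may be tied up by the more basic C4 carbonyl, either of which would erode the enantiomeric purity. The bis-allylic ketal may also lose methanol with rearomatisation during work-up. The fallback replaces asymmetric catalysis by resolution in neutral or basic media.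
- It sets out from 8, and Luche reduction gives the racemic dienol ketal F7.
- Lipase-catalysed acylation (Burkholderia cepacia lipase or CAL-B, vinyl acetate, MTBE, rt) should acylate the enantiomer whose large C4a flank and small C6 flank match the empirical size rule for secondary alcohols. This gives the (5R)-acetate F8, which is separated from the slower-reacting enantiomer.
- K2CO3/MeOH at 0 °C returns the route at 9.

Step 4. The first oxidation starts from a phenol that is chelated and deactivated by the ortho acyl group. Ligand exchange at iodine may be slow, methanol may attack C6 instead of C8, or methanol may add to the product. The fallback separates C8 oxygenation from ketal formation.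
- It sets out from 6, and Teuber oxidation with Fremy's salt (KH2PO4 buffer, acetone–H2O) gives the chromone-5,8-quinone F9.
- Aqueous Na2S2O4 gives the 5,8-dihydroxychromone F10.
- MeI (1 equiv), K2CO3, acetone should methylate only the non-chelated O8.
- The route is rejoined at 7, now isolated, which needs a single equivalent of PhI(OAc)2 in MeOH to reach 8.

**Further compounds**
F1 | step 6 | (5S)-dienol ketal (enantiomer of 9) | COc1ccc(CCc2cc(=O)c3c(o2)C(OC)(OC)C=C[C@@H]3O)cc1OCOC
F2 | step 6 | 5-O-TBS dienol ketal | COc1ccc(CCc2cc(=O)c3c(o2)C(OC)(OC)C=C[C@@H]3O[Si](C)(C)C(C)(C)C)cc1OCOC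
F3 | step 6 | 5,6-trans-6,7-cis diol | COc1ccc(CCc2cc(=O)c3c(o2)C(OC)(OC)[C@@H](O)[C@@H](O)[C@@H]3O[Si](C)(C)C(C)(C)C)cc1OCOC
F4 | step 6 | 5-epi silyl acetonide | COc1ccc(CCc2cc(=O)c3c(o2)C(OC)(OC)[C@H]4OC(C)(C)O[C@H]4[C@@H]3O[Si](C)(C)C(C)(C)C)cc1OCOC
F5 | step 6 | 5-epi alcohol | COc1ccc(CCc2cc(=O)c3c(o2)C(OC)(OC)[C@H]4OC(C)(C)O[C@H]4[C@@H]3O)cc1OCOC
F6 | step 6 | C5 ketone | COc1ccc(CCc2cc(=O)c3c(o2)C(OC)(OC)[C@H]4OC(C)(C)O[C@H]4C3=O)cc1OCOC
F7 | step 5 | racemic dienol ketal | COc1ccc(CCc2cc(=O)c3c(o2)C(OC)(OC)C=CC3O)cc1OCOC
F8 | step 5 | (5R)-acetate | COc1ccc(CCc2cc(=O)c3c(o2)C(OC)(OC)C=C[C@H]3OC(C)=O)cc1OCOC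
F9 | step 4 | chromone-5,8-quinone | COc1ccc(CCc2cc(=O)c3c(o2)C(=O)C=CC3=O)cc1OCOC
F10 | step 4 | 5,8-dihydroxychromone | COc1ccc(CCc2cc(=O)c3c(O)ccc(O)c3o2)cc1OCOC
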